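(Readings and results come from a simulation on assumed constants.)

Multiplying a percent of target by the substrate charged turns it into a concentration, and I build on that easy step.

the same everywhere: initiator 4.5 mM
- summer: substrate 0.0090 M; solid reagent 0.15 M; run made earlier
- midnight: substrate 0.044 M; solid reagent 0.15 M; run made earlier
- dusk: substrate 0.16 M; solid reagent 0.15 M; run made earlier
- alder: substrate 0.050 M; solid reagent 0.150 M; time 30 min
- cedar: substrate 0.015 M; solid reagent 0.150 M; time 30 min
- ash: substrate 0.080 M; solid reagent 0.150 M; time 30 min
- maple: substrate 0.20 M; solid reagent 0.150 M; time 30 min
- elm: substrate 0.012 M; solid reagent 0.150 M; time 30 min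

| run | time / min | target / % |
|---|---|---|
| summer | 1.33 | 1.9 |
| summer | 2.50 | 3.6 |
| summer | 4.00 | 6.3 |
| summer | 8.00 | 11.5 |
| summer | 15.0 | 19.4 |
| midnight | 1.33 | 0.4 |
| midnight | 2.50 | 2.7 |
| midnight | 4.00 | 2.8 |
| midnight | 8.00 | 0.9 |
| midnight | 15.0 | 2.9 |
| dusk | 3.00 | 1.3 |
| dusk | 6.00 | 0 |
| dusk | 10.0 | 1.6 |
| dusk | 12.0 | 0.9 |
| dusk | 15.0 | 1.4 |

(each reading ± 1 percentage point)

* all flasks from highest to lowest amount of target, in percent of the substrate charged, at 30 min (alder / cedar / ash / maple / elm)
* the amount of target, in percent of the substrate charged of the flask you put first, at 30 min
* the amount of target, in percent of the substrate charged of the flask you put last, at 30 min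

- solid, in amounts per volume of the solution: solid reagent
- the numbers in the tables scatter by 1 percentage point (one standard deviation)
- steps under discussion: substrate + second chain carrier -> released group + first chain carrier; 2 second chain carrier -> ended chains; coupling partner + first chain carrier <-> target + second chain carrier; initiator -> 2 initiating radical; target <-> isomer of the product; solid reagent <-> coupling partner; substrate + initiating radical -> capped initiator + first chain carrier
- at the start none of the solid reagent is in solution

1. In the first extreme version, the chain is pseudo-first-order in substrate, so percent at equal times is independent of the charge. Doubling summer's time then gives 35.0% at 30 min, whatever the charge.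

2. In the second extreme version, substrate stays out of the rate-limiting step. [target] at equal times is then independent of the charge, and percent falls as 1/[substrate].

3. Between summer and dusk, substrate rises 17.8-fold and the percent read at 15.0 min falls 13.9-fold, from 19.4% to 1.4%, a ratio that carries the scatter of dusk's small reading. As concentrations, the readings are 0.00175 M in summer, 0.00128 M in midnight and 0.00224 M in dusk. So I place these flasks close to the second version.

4. Summer's substrate is smaller than midnight's or dusk's, so a point of scatter costs it less concentration. From summer's last reading I take the output, the concentration of target gained per minute 1.16 × 10⁻⁴ M min⁻¹, a reading with its scatter.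

5. Output times 30 min gives 0.00349 M. That is 29.1% in elm, which has less substrate than the other asked flasks, and 1.75% in maple, which has more than the other asked flasks. Summer's reading at 4.00 min gives 1.42 × 10⁻⁴ M min⁻¹, faster than the output though with 1 percentage point of scatter in the reading, so I lean a little below these figures.

The forecast gives elm > cedar > alder > ash > maple, with 30% first and 1.9% last, and it names as most likely “slow dissolution of the solid reagent feeding coupling partner”.

The flasks give elm > cedar > alder > ash > maple, with 26.3% first and 1.58% last.

    substrate + second chain carrier → released group + first chain carrier (k = 1700 M⁻¹ s⁻¹)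
    2 second chain carrier → ended chains (k = 1.80 × 10⁶ M⁻¹ s⁻¹)
    coupling partner + first chain carrier ⇌ target + second chain carrier (K = 0.790, k = 15000 M⁻¹ s⁻¹)
    initiator → 2 initiating radical (k = 8.60 × 10⁻⁵ s⁻¹)
    target ⇌ isomer of the product (K = 0.700, k = 6.60 × 10⁻⁴ s⁻¹)
    solid reagent ⇌ coupling partner, rate k6*(cs6 - [coupling partner]) while solid is left; crystals form when [coupling partner] > cs6 (solubility = 25.0 mM, k = 9.70 × 10⁻⁵ s⁻¹)
    substrate + initiating radical → capped initiator + first chain carrier (k = 20000 M⁻¹ s⁻¹)

The output gives elm 29.1% against 26.3%, and for a flask like elm charged with 0.0072 M of substrate it gives 48.5%, where that flask holds 43.8%. In elm, solid reagent goes into solution steadily, with half of that turnover done by 15.0 min and 97.1% of its charge still present at 30.0 min, while coupling partner stands at 8.67 × 10⁻⁷ M. Meanwhile, in elm, target turns into isomer of the product, which reaches 10.1% of the substrate charged at 30.0 min.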